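The numbers in the tables come from a simulation for an exercise.

A minute was a long time in these flasks: the midnight substrate read 23% at 20.0 s, a mean life of 0.227 min on a first-order reading, and the summer and noon readings at 0.200 min, 43% and 42%, barely differed despite their different charges of first nucleophile.

| flask | substrate | first nucleophile | second nucleophile | remark | time |
|---|---|---|---|---|---|
| midnight | 0.18 M | 1.5 equiv | 1.1 equiv | run made earlier |  |
| summer | 0.18 M | 0.75 equiv | 1.1 equiv | run made earlier |  |
| noon | 0.18 M | 3 equiv | 1.1 equiv | run made earlier |  |
| winter | 0.27 M | 1.5 equiv | 1.1 equiv | run made earlier |  |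
| Sunday's | 0.18 M | 1.50 equiv | 1.10 equiv | everything together at the start | 3.0 min |
| Tuesday's | 0.18 M | 1.50 equiv (fed, over 2.5 min) | 1.10 equiv | all else is in the flask from the start; the feed brings no volume worth counting | 3.0 min |
| Friday's | 0.18 M | 1.50 equiv | 1.10 equiv (fed, over 2.5 min) | all else is in the flask from the start; the feed brings no volume worth counting | 3.0 min |

midnight run (percent of the substrate charged)

| time / s | target / % | other capture product / % | substrate / % |
|---|---|---|---|
| 20.0 | 24 | 3 | 23 |
| 40.0 | 20 | 5 | 5 |
| 60.0 | 24 | 5 | 0 |
| 80.0 | 20 | 2 | 1 |
| 120 | 23 | 5 | 0 |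

summer run (percent of the substrate charged)

| time / min | target / % | other capture product / % | substrate / % |
|---|---|---|---|
| 0.200 | 11 | 0 | 43 |
| 0.667 | 13 | 4 | 6 |
| 1.00 | 10 | 4 | 0 |
| 1.50 | 13 | 5 | 0 |
| 2.50 | 14 | 8 | 0 |

noon run (percent of the substrate charged)

| time / min | target / % | other capture product / % | substrate / % |
|---|---|---|---|
| 0.200 | 30 | 2 | 42 |
| 0.667 | 38 | 3 | 5 |
| 1.00 | 36 | 4 | 1 |
| 1.50 | 35 | 6 | 0 |
| 2.50 | 33 | 4 | 0 |

winter run (percent of the substrate charged)

| time / min | target / % | other capture product / % | substrate / % |
|---|---|---|---|
| 0.200 | 25 | 3 | 39 |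
| 0.667 | 32 | 3 | 7 |
| 1.00 | 27 | 9 | 4 |
| 1.50 | 22 | 3 | 2 |
| 2.50 | 22 | 3 | 0 |

(each reading ± 2 percentage points)

- the best flask by share of target in target plus other capture product; "all alike" if 1.5 percentage points covers them all (Sunday's / Tuesday's / Friday's / all alike)
- share of target in target plus other capture product at the end, Sunday's
- share of target in target plus other capture product at the end, Tuesday's
- share of target in target plus other capture product at the end, Friday's



Tuesday's received the same 1.50 equiv of first nucleophile as Sunday's, yet I reckoned that its substrate met 0.136 equiv. The two numbers fit because the mean life was shorter than the feed: a steady starved feed offers, on average over the substrate's decay, the charge times mean life over feed time, neglecting consumption. On Friday's, the same reckoning gave 0.0998 equiv of second nucleophile.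

The midnight readings from 60.0 s on gave target over other capture product as 5.58. Dividing by the charge ratio gave 4.09, the selectivity factor: target per other capture product at equal c(first nucleophile) and c(second nucleophile). Noon and summer read 2.72 and 3.19, so this is a loose reading; I kept midnight's because its charges are Sunday's. Taking the share as the ratio over one plus the ratio, I reckoned 84.8% for Sunday's, 33.6% for Tuesday's (ratio 0.507) and 98.4% for Friday's.

The forecast gave 84%, 37% and 97% and chose Friday's, reasoning that “second nucleophile averages about 0.1 equiv”. The flasks gave 83.9%, 33.3% and 98.2%, and Friday's was best.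

    substrate → intermediate (k = 0.0750 s⁻¹)
    first nucleophile + intermediate → target (k = 2.10 M⁻¹ s⁻¹)
    second nucleophile + intermediate → other capture product (k = 0.420 M⁻¹ s⁻¹)
    intermediate → solvolysis product (k = 0.950 s⁻¹)
    substrate + intermediate → side product (k = 0.310 M⁻¹ s⁻¹)
    target ⇌ isomer of the product (K = 0.570, k = 0.0150 s⁻¹)
    second nucleophile ⇌ dormant form (K = 1.00, k = 0.0320 s⁻¹)

Tuesday's ended with target 2.75% and other capture product 5.51%, a ratio of 0.499 against my 0.507. The neighbouring flask was Tuesday's with 0.600 equiv of first nucleophile. The same mean life put 0.0544 equiv before its substrate, and 4.09 times that over 1.10 equiv gave a ratio of 0.203, a share of 16.9%. That flask gave 17.0%, with target 1.15% and other capture product 5.64% at 3.00 min.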